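**Retrosynthetic overview**

1. The target is a 6,7-seco-ent-kaurane 7,20-lactone. Ring D (C13–C16) comes last, by tin-mediated enyne radical cyclization after ethynyl addition (C16, C17) to a formyl group on C8 (C15).
2. Ring C (C8–C14 and C9–C11) comes from a Diels–Alder reaction of the 8-formyl-Δ8,9 spirolactone with (1E,3E)-1,4-bis(silyloxy)butadiene, which sets C8, C9, C11 and C14 together.
3. The spirolactone ring (C7, C8, C9, C10, C20, O) comes from oxidative lactonization of a 7,20-diol; O1 is acetylated before the C20 hydroxyl is released.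
4. The strategy rests on ring A: the C1 oxygen and C20 on the quaternary C10 are cis (a 1,3-diol). A C1–O–SiMe2–CH2 tether therefore delivers C20 to C10 of a C5=C10 enoate by 5-exo radical closure, and Tamao oxidation frees the diol.
5. Ring order: A (from 4,4-dimethylcyclohexane-1,3-dione, C1 by CBS reduction), temporary oxasilolane, lactone, C, D.

Key step: step 11

Remark: ent-kaurane locants are used for all intermediates; C15 in 35–37 is a mixture of epimers that converges in step 25.

**Route**

Step 1
Reactants: 1 4,4-dimethylcyclohexane-1,3-dione; 2 allyl bromide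
Product: 3 2-allyl-4,4-dimethylcyclohexane-1,3-dione
Conditions: KOH (1 M aq.), Cu powder (cat.), rt
Reagents that add atoms: none
Why: C-allylation of the cyclic 1,3-dione enolate in water, where allylic halides alkylate on carbon; C2 of the dione becomes C10 and the allyl group becomes the C9–C8–C7 chain.

Step 2
Reactants: 3 2-allyl-4,4-dimethylcyclohexane-1,3-dione
Product: 4 2-allyl-3-isobutoxy-6,6-dimethylcyclohex-2-en-1-one
Conditions: i-BuOH, TsOH·H2O (cat.), PhMe, reflux, Dean–Stark
Reagents that add atoms: 2-methylpropan-1-ol CC(C)CO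
Why: acid-catalysed vinylogous ester formation, in which the alcohol should attack the carbonyl remote from the gem-dimethyl group and leave the hindered ketone (future C5) for the later 1,2-addition.

Step 3
Reactants: 4 2-allyl-3-isobutoxy-6,6-dimethylcyclohex-2-en-1-one
Product: 6 2-(3-hydroxypropyl)-3-isobutoxy-6,6-dimethylcyclohex-2-en-1-one, via 9-BBN alkylborane 5 (not isolated)
Conditions: 9-BBN, THF, 0 °C → rt; then NaOH (3 M aq.), 30% H2O2, 0 °C
Reagents that add atoms: hydrogen peroxide OO
Why: anti-Markovnikov hydroboration–oxidation of the terminal alkene, which 9-BBN attacks far faster than the deactivated vinylogous ester carbonyl, gives the C7 carbinol.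

Step 4
Reactants: 6 2-(3-hydroxypropyl)-3-isobutoxy-6,6-dimethylcyclohex-2-en-1-one
Product: 7 2-[3-(tert-butyldimethylsilyloxy)propyl]-3-isobutoxy-6,6-dimethylcyclohex-2-en-1-one
Conditions: TBSCl, imidazole, CH2Cl2, rt
Reagents that add atoms: tert-butyldimethylsilyl chloride CC(C)(C)[Si](C)(C)Cl
Why: routine silylation of the primary alcohol; TBS is chosen for O7 so that it can later be removed together with the C20 silyl ether.

Step 5
Reactants: 7 2-[3-(tert-butyldimethylsilyloxy)propyl]-3-isobutoxy-6,6-dimethylcyclohex-2-en-1-one; 8 vinylmagnesium bromide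
Product: 10 2-[3-(tert-butyldimethylsilyloxy)propyl]-4,4-dimethyl-3-vinylcyclohex-2-en-1-one, via tertiary carbinol 9 (not isolated)
Conditions: THF, 0 °C → rt; then HCl (1 M aq.), 0 °C, short contact
Reagents that add atoms: water O
Why: Stork–Danheiser sequence, in which 1,2-addition to the vinylogous ester carbonyl and brief acid hydrolysis transpose the enone so that the ketone sits at C1 and the new carbon (C6) at C5 next to the gem-dimethyl group.

Step 6
Reactants: 10 2-[3-(tert-butyldimethylsilyloxy)propyl]-4,4-dimethyl-3-vinylcyclohex-2-en-1-one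
Product: 11 2-[3-(tert-butyldimethylsilyloxy)propyl]-6,6-dimethyl-3-oxocyclohex-1-ene-1-carbaldehyde
Conditions: OsO4 (cat.), NaIO4, 2,6-lutidine, dioxane/H2O, rt
Reagents that add atoms: sodium periodate [Na+].[O-]I(=O)(=O)=O
Why: Lemieux–Johnson cleavage of the terminal vinyl group, which is far more reactive towards OsO4 than the tetrasubstituted, electron-poor ring alkene.

Step 7
Reactants: 11 2-[3-(tert-butyldimethylsilyloxy)propyl]-6,6-dimethyl-3-oxocyclohex-1-ene-1-carbaldehyde
Product: 12 2-[3-(tert-butyldimethylsilyloxy)propyl]-6,6-dimethyl-3-oxocyclohex-1-ene-1-carboxylic acid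
Conditions: NaClO2, NaH2PO4, 2-methylbut-2-ene, t-BuOH/H2O, rt
Reagents that add atoms: sodium chlorite [Na+].[O-]Cl=O
Why: Pinnick oxidation converts the enal to the acid without touching the enone or the silyl ether.

Step 8
Reactants: 12 2-[3-(tert-butyldimethylsilyloxy)propyl]-6,6-dimethyl-3-oxocyclohex-1-ene-1-carboxylic acid
Product: 13 methyl 2-[3-(tert-butyldimethylsilyloxy)propyl]-6,6-dimethyl-3-oxocyclohex-1-ene-1-carboxylate
Conditions: MeI, K2CO3, DMF, rt
Reagents that add atoms: iodomethane CI
Why: O-alkylation of the carboxylate gives the C6 methyl ester that activates C10 as a radical acceptor.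

Step 9
Reactants: 13 methyl 2-[3-(tert-butyldimethylsilyloxy)propyl]-6,6-dimethyl-3-oxocyclohex-1-ene-1-carboxylate
Product: 14 methyl (3S)-2-[3-(tert-butyldimethylsilyloxy)propyl]-3-hydroxy-6,6-dimethylcyclohex-1-ene-1-carboxylate
Conditions: (R)-1-methyl-3,3-diphenyltetrahydro-1H,3H-pyrrolo[1,2-c][1,3,2]oxazaborole ((R)-Me-CBS, 0.2 equiv), BH3·SMe2, THF, −20 °C; MeOH quench
Reagents that add atoms: none
Why: Corey–Bakshi–Shibata reduction, in which the catalyst distinguishes the substituted alkenyl flank (large) from the ring methylene (small) of the 2-substituted cyclohexenone, so the (R)-oxazaborolidine should give the (S)-alcohol at C1.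

Step 10
Reactants: 14 methyl (3S)-2-[3-(tert-butyldimethylsilyloxy)propyl]-3-hydroxy-6,6-dimethylcyclohex-1-ene-1-carboxylate; 15 (bromomethyl)chlorodimethylsilane
Product: 16 methyl (3S)-3-{[(bromomethyl)dimethylsilyl]oxy}-2-[3-(tert-butyldimethylsilyloxy)propyl]-6,6-dimethylcyclohex-1-ene-1-carboxylate
Conditions: Et3N, DMAP (4-dimethylaminopyridine, cat.), CH2Cl2, 0 °C; used without chromatography
Reagents that add atoms: none
Why: silylation of the allylic alcohol with the chlorosilane installs the O1–Si–CH2Br tether.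

Step 11
Reactants: 16 methyl (3S)-3-{[(bromomethyl)dimethylsilyl]oxy}-2-[3-(tert-butyldimethylsilyloxy)propyl]-6,6-dimethylcyclohex-1-ene-1-carboxylate
Product: 17 oxasilolane ester: ring A cis-fused to a 1-oxa-2-silacyclopentane (O1–SiMe2–C20H2), C10 quaternary with the (CH2)3OTBS chain, C5 CO2Me cis to C20
Conditions: Bu3SnH (syringe pump), AIBN (azobisisobutyronitrile, cat.), PhH, 80 °C, high dilution
Reagents that add atoms: none
Why: Bu3Sn• abstracts bromine from 16 to give the nucleophilic silylmethyl radical, which adds to C10, the β-carbon of the C5=C10 enoate, and the ester-stabilised C5 radical then takes hydrogen from Bu3SnH. The closest known reaction type is the silicon-tethered radical cyclization of (bromomethyl)dimethylsilyl ethers of allylic alcohols, used to place an angular hydroxymethyl group cis to a neighbouring hydroxyl. The oxasilolane (Si, C20, C10, C1, O1) closes in the 5-exo-trig mode; the 6-endo alternative would attack C5 beside the gem-dimethyl group and leave an unstabilised radical on C10. C10 is controlled by the tether, because the O1–Si–C20 chain can reach only the face of C10 that carries O1, so C20 ends cis to the C1 oxygen. C5 is controlled by hydrogen delivery to the face opposite the axial C20 arm and the axial C4 methyl, which should place the ester cis to C20. The step needs closure to outrun direct reduction of the first radical at a fully substituted carbon, which the polarity match with the enoate and slow addition of the stannane at high dilution secure.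

Step 12
Reactants: 17 oxasilolane ester
Product: 18 oxasilolane C6 alcohol (C5 CH2OH)
Conditions: i-Bu2AlH (3 equiv), CH2Cl2, −78 → 0 °C; Rochelle salt work-up
Reagents that add atoms: none
Why: hydride reduction of the hindered ester to the C6 carbinol under neutral work-up, which leaves the Si–O and Si–C bonds of the tether intact.

Step 13
Reactants: 18 oxasilolane C6 alcohol
Product: 19 oxasilolane C6 TBDPS ether
Conditions: TBDPSCl, imidazole, DMF, rt
Reagents that add atoms: tert-butyldiphenylsilyl chloride CC(C)(C)[Si](Cl)(c1ccccc1)c1ccccc1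
Why: silylation of the only free (primary) hydroxyl with a group that outlasts the later removal of TBS ethers and also shields the C5 side of the future lactone.

Step 14
Reactants: 19 oxasilolane C6 TBDPS ether
Product: 20 1,20-diol (C1 OH and C20 OH cis on ring A; 6-OTBDPS, 7-OTBS)
Conditions: 30% H2O2, KF, KHCO3, THF/MeOH, rt
Reagents that add atoms: hydrogen peroxide OO
Why: Tamao oxidation, in which C20 migrates from the fluoride-activated alkoxysilane to oxygen with retention and the Si–O1 bond is hydrolysed, releases the cis 1,3-diol.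

Step 15
Reactants: 20 1,20-diol
Product: 21 20-O-TBS ether with free C1 OH
Conditions: TBSCl (1.1 equiv), imidazole, CH2Cl2, 0 °C
Reagents that add atoms: tert-butyldimethylsilyl chloride CC(C)(C)[Si](C)(C)Cl
Why: the primary C20 hydroxyl is silylated faster than the secondary C1 hydroxyl next to the quaternary C10, which differentiates the two oxygens.

Step 16
Reactants: 21 20-O-TBS ether
Product: 22 1-O-acetate (6-OTBDPS, 7-OTBS, 20-OTBS)
Conditions: Ac2O, pyridine, DMAP (cat.), rt
Reagents that add atoms: acetic anhydride CC(=O)OC(C)=O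
Why: acetylation of the only free hydroxyl installs the C1 acetate of the target before any oxygen that could compete is present.

Step 17
Reactants: 22 1-O-acetate
Product: 23 7,20-diol 1-acetate (6-OTBDPS)
Conditions: HF·pyridine, THF/pyridine, 0 °C
Reagents that add atoms: none
Why: the two primary TBS ethers are cleaved much faster than the TBDPS ether, and the weakly acidic medium suppresses 1,3-acetyl migration from O1 to O20.

Step 18
Reactants: 23 7,20-diol 1-acetate
Product: 24 spirolactone (C7(=O)–O–C20), 1-OAc, 6-OTBDPS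
Conditions: TEMPO (2,2,6,6-tetramethylpiperidin-1-oxyl, 0.2 equiv), PhI(OAc)2 (2.5 equiv), CH2Cl2, rt
Reagents that add atoms: none
Why: oxidative lactonization, in which the unhindered C7 carbinol is oxidised first, the aldehyde is trapped by the neopentyl C20 hydroxyl as a six-membered lactol and oxidised on, so the carbonyl ends at C7; O1 is capped and cannot compete for C7.

Step 19
Reactants: 24 spirolactone; 25 tert-butoxybis(dimethylamino)methane
Product: 27 8-(hydroxymethylene) lactone (enol form of the 8-formyl lactone), via enaminolactone 26 (not isolated)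
Conditions: PhMe, 80 °C; then HCl (1 M aq.), THF, rt
Reagents that add atoms: water O
Why: aminomethylenation of the lactone α-methylene (C8) with the formamide acetal under neutral conditions that should spare the less acidic acetate, then acid hydrolysis of the vinylogous carbamate, installs C15.

Step 20
Reactants: 27 8-(hydroxymethylene) lactone
Product: 29 8-formyl-Δ8,9 spirolactone, via formyl selenide 28 (not isolated)
Conditions: PhSeCl, pyridine, CH2Cl2, 0 °C; then 30% H2O2, 0 °C; used crude
Reagents that add atoms: none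
Why: α-selenenylation of the enolised β-dicarbonyl and selenoxide syn-elimination, which can run only towards C9 because C8 has no other β-hydrogen, give the doubly activated C8=C9 dienophile.

Step 21
Reactants: 30 (1E,3E)-buta-1,3-diene-1,4-diyl diacetate
Product: 32 (1E,3E)-1,4-bis(tert-butyldimethylsilyloxy)buta-1,3-diene, via dilithium dienediolate 31 (not isolated)
Conditions: MeLi (4 equiv), DME, −40 → 0 °C; then TBSCl, DMPU, −78 °C → rt
Reagents that add atoms: tert-butyldimethylsilyl chloride CC(C)(C)[Si](C)(C)Cl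
Why: cleavage of both enol acetates with MeLi gives the bis-enolate with retention of the (E,E) geometry and O-silylation gives the bis(silyl enol ether).

Step 22
Reactants: 29 8-formyl-Δ8,9 spirolactone; 32 (1E,3E)-1,4-bis(tert-butyldimethylsilyloxy)buta-1,3-diene
Product: 33 Diels–Alder adduct: ring C cyclohexene (C12=C13) cis-fused to the lactone, 11,14-bis-OTBS cis to the C8 formyl group and to H9
Conditions: 32 (3 equiv), ZnCl2 (0.2 equiv), CH2Cl2, −40 → 0 °C
Reagents that add atoms: none
Why: normal-demand Diels–Alder reaction of the doubly activated C8=C9 alkene, in which ZnCl2 chelated between the lactone and formyl oxygens keeps the formyl group s-trans to the alkene (no oxadiene), the formyl group sits endo while the spiro ring stays exo so both silyloxy groups end cis to C15 and H9, and the diene should add to the lactone face on the C1 side, away from the C5 arm with its C6 silyl ether, so that C8, C9, C11 and C14 are set together.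

Step 23
Reactants: 33 Diels–Alder adduct; 34 ethynylmagnesium bromide
Product: 35 propargylic alcohol (C15 OH, C16≡C17; C15 epimers)
Conditions: THF, −78 °C; AcOH quench at −78 °C
Reagents that add atoms: none
Why: 1,2-addition of the small acetylide Grignard reagent to the neopentyl aldehyde, the most electrophilic carbonyl present, with a cold quench so that the β-alkoxide of the lactone does not undergo retro-aldol cleavage; the C15 configuration is irrelevant.

Step 24
Reactants: 35 propargylic alcohol
Product: 37 tetracyclic allylic alcohol (bicyclo[3.2.1]octane with 16-methylene and 15-OH), via vinylstannane 36 (not isolated)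
Conditions: Bu3SnH (syringe pump), AIBN (cat.), PhH, 80 °C; then pyridinium p-toluenesulfonate, CH2Cl2, rt
Reagents that add atoms: none
Why: tin hydride-mediated enyne radical cyclization, in which Bu3Sn• adds to the terminal alkyne carbon C17, the C16 vinyl radical closes 5-exo-trig onto C13 (the C12 radical is then reduced) and acid protodestannylates the vinylstannane to the exocyclic methylene; C13 can form only with C16 on the face that carries C15, so its configuration follows from C8.

Step 25
Reactants: 37 tetracyclic allylic alcohol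
Product: 38 15-ketone (1-OAc, 6-OTBDPS, 11,14-bis-OTBS)
Conditions: Dess–Martin periodinane, NaHCO3, CH2Cl2, rt
Reagents that add atoms: none
Why: Dess–Martin oxidation of the only free hydroxyl gives the α-methylene ketone; C8 is quaternary, so the β-keto lactone cannot enolise or epimerise.

Step 26
Reactants: 38 15-ketone
Product: 39 target CNP0225182.1
Conditions: HF·pyridine, THF, 0 °C → rt
Reagents that add atoms: none
Why: fluoride cleavage of the three silyl ethers under mildly acidic conditions, which leave the acetate and the exocyclic enone untouched and avoid base-induced retro-aldol cleavage of the C14 β-hydroxy ketone.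

**Compound list**

1 | 4,4-dimethylcyclohexane-1,3-dione | CC1(C)CCC(=O)CC1=O | starting material
2 | allyl bromide | C=CCBr | starting material
3 | 2-allyl-4,4-dimethylcyclohexane-1,3-dione | C=CCC1C(=O)CCC(C)(C)C1=O | intermediate
4 | 2-allyl-3-isobutoxy-6,6-dimethylcyclohex-2-en-1-one | C=CCC1=C(OCC(C)C)CCC(C)(C)C1=O | intermediate
5 | 9-[3-(2-isobutoxy-5,5-dimethyl-6-oxocyclohex-1-en-1-yl)propyl]-9-borabicyclo[3.3.1]nonane | CC(C)COC1=C(CCCB2C3CCCC2CCC3)C(=O)C(C)(C)CC1 | intermediate
6 | 2-(3-hydroxypropyl)-3-isobutoxy-6,6-dimethylcyclohex-2-en-1-one | OCCCC1=C(OCC(C)C)CCC(C)(C)C1=O | intermediate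
7 | 2-[3-(tert-butyldimethylsilyloxy)propyl]-3-isobutoxy-6,6-dimethylcyclohex-2-en-1-one | CC(C)COC1=C(CCCO[Si](C)(C)C(C)(C)C)C(=O)C(C)(C)CC1 | intermediate
8 | vinylmagnesium bromide | C=C[Mg]Br | starting material
9 | 2-[3-(tert-butyldimethylsilyloxy)propyl]-3-isobutoxy-6,6-dimethyl-1-vinylcyclohex-2-en-1-ol (racemic, as its magnesium alkoxide) | C=CC1(O)C(CCCO[Si](C)(C)C(C)(C)C)=C(OCC(C)C)CCC1(C)C | intermediate
10 | 2-[3-(tert-butyldimethylsilyloxy)propyl]-4,4-dimethyl-3-vinylcyclohex-2-en-1-one | C=CC1=C(CCCO[Si](C)(C)C(C)(C)C)C(=O)CCC1(C)C | intermediate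
11 | 2-[3-(tert-butyldimethylsilyloxy)propyl]-6,6-dimethyl-3-oxocyclohex-1-ene-1-carbaldehyde | O=CC1=C(CCCO[Si](C)(C)C(C)(C)C)C(=O)CCC1(C)C | intermediate
12 | 2-[3-(tert-butyldimethylsilyloxy)propyl]-6,6-dimethyl-3-oxocyclohex-1-ene-1-carboxylic acid | OC(=O)C1=C(CCCO[Si](C)(C)C(C)(C)C)C(=O)CCC1(C)C | intermediate
13 | methyl 2-[3-(tert-butyldimethylsilyloxy)propyl]-6,6-dimethyl-3-oxocyclohex-1-ene-1-carboxylate | COC(=O)C1=C(CCCO[Si](C)(C)C(C)(C)C)C(=O)CCC1(C)C | intermediate
14 | methyl (3S)-2-[3-(tert-butyldimethylsilyloxy)propyl]-3-hydroxy-6,6-dimethylcyclohex-1-ene-1-carboxylate | COC(=O)C1=C(CCCO[Si](C)(C)C(C)(C)C)[C@@H](O)CCC1(C)C | intermediate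
15 | (bromomethyl)chlorodimethylsilane | C[Si](C)(Cl)CBr | starting material
16 | methyl (3S)-3-{[(bromomethyl)dimethylsilyl]oxy}-2-[3-(tert-butyldimethylsilyloxy)propyl]-6,6-dimethylcyclohex-1-ene-1-carboxylate | COC(=O)C1=C(CCCO[Si](C)(C)C(C)(C)C)[C@@H](O[Si](C)(C)CBr)CCC1(C)C | intermediate
17 | oxasilolane ester (O1–SiMe2–C20 bridge cis-fused to ring A; C10 chain (CH2)3OTBS; C5 CO2Me cis to C20) | C[Si]1(C)C[C@]2([C@@H](O1)CCC(C)(C)[C@H]2C(=O)OC)CCCO[Si](C)(C)C(C)(C)C | intermediate
18 | oxasilolane C6 alcohol | C[Si]1(C)C[C@]2([C@@H](O1)CCC(C)(C)[C@H]2CO)CCCO[Si](C)(C)C(C)(C)C | intermediate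
19 | oxasilolane C6 TBDPS ether | C[Si]1(C)C[C@]2([C@@H](O1)CCC(C)(C)[C@H]2CO[Si](c3ccccc3)(c3ccccc3)C(C)(C)C)CCCO[Si](C)(C)C(C)(C)C | intermediate
20 | 1,20-diol (6-OTBDPS, 7-OTBS) | OC[C@]1([C@@H](O)CCC(C)(C)[C@H]1CO[Si](c2ccccc2)(c2ccccc2)C(C)(C)C)CCCO[Si](C)(C)C(C)(C)C | intermediate
21 | 20-O-TBS ether with free C1 hydroxyl | CC(C)(C)[Si](C)(C)OC[C@]1([C@@H](O)CCC(C)(C)[C@H]1CO[Si](c2ccccc2)(c2ccccc2)C(C)(C)C)CCCO[Si](C)(C)C(C)(C)C | intermediate
22 | 1-O-acetate (6-OTBDPS, 7-OTBS, 20-OTBS) | CC(C)(C)[Si](C)(C)OC[C@]1([C@@H](OC(C)=O)CCC(C)(C)[C@H]1CO[Si](c2ccccc2)(c2ccccc2)C(C)(C)C)CCCO[Si](C)(C)C(C)(C)C | intermediate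
23 | 7,20-diol 1-acetate (6-OTBDPS) | OC[C@]1([C@@H](OC(C)=O)CCC(C)(C)[C@H]1CO[Si](c2ccccc2)(c2ccccc2)C(C)(C)C)CCCO | intermediate
24 | spirolactone (7,20-olide; 1-OAc, 6-OTBDPS) | O=C1OC[C@]2([C@@H](OC(C)=O)CCC(C)(C)[C@H]2CO[Si](c3ccccc3)(c3ccccc3)C(C)(C)C)CC1 | intermediate
25 | tert-butoxybis(dimethylamino)methane | CN(C)C(OC(C)(C)C)N(C)C | starting material
26 | (E)-8-(dimethylaminomethylene) spirolactone | CN(C)/C=C1/C(=O)OC[C@]2([C@@H](OC(C)=O)CCC(C)(C)[C@H]2CO[Si](c3ccccc3)(c3ccccc3)C(C)(C)C)C1 | intermediate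
27 | (Z)-8-(hydroxymethylene) spirolactone (enol of the 8-formyl lactone) | O/C=C1\C(=O)OC[C@]2([C@@H](OC(C)=O)CCC(C)(C)[C@H]2CO[Si](c3ccccc3)(c3ccccc3)C(C)(C)C)C1 | intermediate
28 | 8-formyl-8-(phenylselanyl) spirolactone (C8 epimers) | O=CC1([Se]c2ccccc2)C(=O)OC[C@]3([C@@H](OC(C)=O)CCC(C)(C)[C@H]3CO[Si](c4ccccc4)(c4ccccc4)C(C)(C)C)C1 | intermediate
29 | 8-formyl-Δ8,9 spirolactone | O=C1OC[C@]2([C@@H](OC(C)=O)CCC(C)(C)[C@H]2CO[Si](c3ccccc3)(c3ccccc3)C(C)(C)C)C=C1C=O | intermediate
30 | (1E,3E)-buta-1,3-diene-1,4-diyl diacetate | CC(=O)O/C=C/C=C/OC(C)=O | starting material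
31 | dilithium (1E,3E)-buta-1,3-diene-1,4-diolate | [Li+].[Li+].[O-]/C=C/C=C/[O-] | intermediate
32 | (1E,3E)-1,4-bis(tert-butyldimethylsilyloxy)buta-1,3-diene | CC(C)(C)[Si](C)(C)O/C=C/C=C/O[Si](C)(C)C(C)(C)C | intermediate
33 | Diels–Alder adduct (C8 CHO; C12=C13; 11,14-bis-OTBS) | O=C[C@@]23C(=O)OC[C@]4([C@@H](OC(C)=O)CCC(C)(C)[C@H]4CO[Si](c5ccccc5)(c5ccccc5)C(C)(C)C)[C@@H]2[C@@H](O[Si](C)(C)C(C)(C)C)C=C[C@H]3O[Si](C)(C)C(C)(C)C | intermediate
34 | ethynylmagnesium bromide | C#C[Mg]Br | starting material
35 | propargylic alcohol (C15 epimers) | C#CC(O)[C@@]23C(=O)OC[C@]4([C@@H](OC(C)=O)CCC(C)(C)[C@H]4CO[Si](c5ccccc5)(c5ccccc5)C(C)(C)C)[C@@H]2[C@@H](O[Si](C)(C)C(C)(C)C)C=C[C@H]3O[Si](C)(C)C(C)(C)C | intermediate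
36 | C17 tributylstannyl 16-methylene tetracycle (alkene and C15 isomers) | CCCC[Sn](CCCC)(CCCC)C=C1C(O)[C@@]23C(=O)OC[C@]4([C@@H](OC(C)=O)CCC(C)(C)[C@H]4CO[Si](c5ccccc5)(c5ccccc5)C(C)(C)C)[C@@H]2[C@@H](O[Si](C)(C)C(C)(C)C)C[C@@H]1[C@H]3O[Si](C)(C)C(C)(C)C | intermediate
37 | tetracyclic allylic alcohol (15-OH, 16-methylene; C15 epimers) | C=C1C(O)[C@@]23C(=O)OC[C@]4([C@@H](OC(C)=O)CCC(C)(C)[C@H]4CO[Si](c5ccccc5)(c5ccccc5)C(C)(C)C)[C@@H]2[C@@H](O[Si](C)(C)C(C)(C)C)C[C@@H]1[C@H]3O[Si](C)(C)C(C)(C)C | intermediate
38 | 15-ketone (1-OAc, 6-OTBDPS, 11,14-bis-OTBS) | C=C1C(=O)[C@@]23C(=O)OC[C@]4([C@@H](OC(C)=O)CCC(C)(C)[C@H]4CO[Si](c5ccccc5)(c5ccccc5)C(C)(C)C)[C@@H]2[C@@H](O[Si](C)(C)C(C)(C)C)C[C@@H]1[C@H]3O[Si](C)(C)C(C)(C)C | intermediate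
39 | CNP0225182.1 (1-acetoxy-6,11,14-trihydroxy-15-oxo-6,7-seco-ent-kaur-16-en-7,20-olide) | C=C1C(=O)[C@@]23C(=O)OC[C@]4([C@@H](OC(C)=O)CCC(C)(C)[C@H]4CO)[C@@H]2[C@@H](O)C[C@@H]1[C@H]3O | target

**Totals**

Total step count: 26. Longest linear sequence: 25 steps (steps 1–20 and 22–26; step 21 makes the diene in a side branch).

**Steps most likely to fail**

1. Step 11 (key step). The silylmethyl radical may be reduced by the stannane before it closes onto the fully substituted C10, or hydrogen may be delivered to the other face of C5. Base equilibration of the ester is not relied on, because an ester flanked by two quaternary carbons has no clear equatorial preference. Fallback: set out from 16 and exchange bromide for iodide (NaI, acetone) to give the (iodomethyl)dimethylsilyl ether F1. Cyclise F1 with SmI2, HMPA and t-BuOH in THF. Single-electron reduction gives the same tethered radical in a medium without a hydrogen-atom donor; after 5-exo closure the C5 radical is reduced to the samarium enolate, which t-BuOH protonates from the open face. The route is rejoined at 17.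

2. Step 22. The bis(silyloxy)diene may be consumed by Mukaiyama-type conjugate addition or by inverse-demand hetero-cycloaddition onto the formyl enoate; cycloaddition at the neopentyl C9 may be too slow for a diene substituted at both termini; or the diene may approach the lactone face on the C5 side, since the C1 face also carries an acetoxy group. Fallback (the two oxygens are introduced after ring C; this removes the first two failure modes, while the facial preference stays substrate-controlled): set out from 29 and run the cycloaddition with (E)-buta-1,3-dien-1-yl acetate to give the 14-acetoxy adduct F2. Palladium-catalysed 1,4-elimination (Pd(PPh3)4, Et3N, dioxane, 80 °C) gives the ring C cyclohexa-1,3-diene aldehyde F3, and ethynylmagnesium bromide gives the dienyl propargylic alcohol F4. Singlet oxygen (O2, tetraphenylporphyrin, hν) should add across C11 and C14 on the face away from C10 to give the endoperoxide F5, which thiourea reduces to the cis-11,14-diol F6. Bu3SnH/AIBN followed by pyridinium p-toluenesulfonate closes ring D to the tetracyclic triol F7, MnO2 oxidises only the allylic C15 hydroxyl to give the enone diol F8, and HF·pyridine removes the TBDPS ether to rejoin the route at 39.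

3. Step 24. The vinyl radical may be reduced before it closes, or may close 6-endo at C12 to a bicyclo[2.2.2]octane, because closure at C13 needs ring C in the conformer with C15 axial and the C11 silyl ether syn-axial. Fallback: set out from 35 and use a palladium hydride reductive enyne cyclization (Pd2(dba)3, P(o-tol)3, AcOH, Et3SiH, PhMe). H–Pd adds across the alkyne, the vinylpalladium inserts the C12=C13 alkene in the 5-exo mode, and the C12–Pd bond, which has no syn β-hydrogen (H11 and H13 are on the opposite face), is reduced by the silane. This gives 37 directly, where the route is rejoined.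

**Further compounds**

F1 | step 11 | methyl (3S)-2-[3-(tert-butyldimethylsilyloxy)propyl]-3-{[(iodomethyl)dimethylsilyl]oxy}-6,6-dimethylcyclohex-1-ene-1-carboxylate | COC(=O)C1=C(CCCO[Si](C)(C)C(C)(C)C)[C@@H](O[Si](C)(C)CI)CCC1(C)C
F2 | step 22 | 14-acetoxy Diels–Alder adduct (C8 CHO, C12=C13, C11 H2) | O=C[C@@]23C(=O)OC[C@]4([C@@H](OC(C)=O)CCC(C)(C)[C@H]4CO[Si](c5ccccc5)(c5ccccc5)C(C)(C)C)[C@@H]2CC=C[C@H]3OC(C)=O
F3 | step 22 | ring C cyclohexa-1,3-diene aldehyde (C11=C12, C13=C14) | O=C[C@@]23C(=O)OC[C@]4([C@@H](OC(C)=O)CCC(C)(C)[C@H]4CO[Si](c5ccccc5)(c5ccccc5)C(C)(C)C)[C@@H]2C=CC=C3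
F4 | step 22 | dienyl propargylic alcohol (C15 epimers) | C#CC(O)[C@@]23C(=O)OC[C@]4([C@@H](OC(C)=O)CCC(C)(C)[C@H]4CO[Si](c5ccccc5)(c5ccccc5)C(C)(C)C)[C@@H]2C=CC=C3
F5 | step 22 | 11,14-endoperoxide | C#CC(O)[C@@]23C(=O)OC[C@]4([C@@H](OC(C)=O)CCC(C)(C)[C@H]4CO[Si](c5ccccc5)(c5ccccc5)C(C)(C)C)[C@@H]2[C@@H]6C=C[C@H]3OO6
F6 | step 22 | cis-11,14-diol propargylic alcohol (triol) | C#CC(O)[C@@]23C(=O)OC[C@]4([C@@H](OC(C)=O)CCC(C)(C)[C@H]4CO[Si](c5ccccc5)(c5ccccc5)C(C)(C)C)[C@@H]2[C@@H](O)C=C[C@H]3O
F7 | step 22 | tetracyclic 11,14,15-triol with 16-methylene (6-OTBDPS) | C=C1C(O)[C@@]23C(=O)OC[C@]4([C@@H](OC(C)=O)CCC(C)(C)[C@H]4CO[Si](c5ccccc5)(c5ccccc5)C(C)(C)C)[C@@H]2[C@@H](O)C[C@@H]1[C@H]3O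
F8 | step 22 | 6-O-TBDPS ether of the target (15-ketone, 11,14-diol) | C=C1C(=O)[C@@]23C(=O)OC[C@]4([C@@H](OC(C)=O)CCC(C)(C)[C@H]4CO[Si](c5ccccc5)(c5ccccc5)C(C)(C)C)[C@@H]2[C@@H](O)C[C@@H]1[C@H]3O
F0 | step 24 | none | none
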